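In the dusk run ZuQe gains 8.4 percentage points over the 9.50 min up to 12.0 min but 8.7 points over the 18.0 min after it, a slower climb, while Zu still reads 83.7% at 30.0 min; this flask therefore looks to be nearing the equilibrium of Zu + Qe ⇌ ZuQe with Zu in hand. The unit to count in is the lifetime of that approach, the time in which the gap between ZuQe and its plateau shrinks by a factor e, τ = 22.8 min, got from the ratio of the two slopes and the spacing of their midpoints, a reading that carries the scatter of 0.5 points.

- dusk: Zu 0.72 M; Dz 1.08 M; Jy 0.072 M; the very flask that is asked about, followed so far
- flask: Zu 0.72 M; Dz 1.08 M; Jy 0.0720 M; time 1.0 h; volume of the second phase over the first 0.50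

dusk run (percent of the Zu charged)

| time / min | ZuQe / % | Zu / % |
|---|---|---|
| 2.50 | 0.3 | 98.5 |
| 6.00 | 4.3 | 95.7 |
| 12.0 | 8.7 | 90.9 |
| 30.0 | 17.4 | 83.7 |

(standard deviation of a reading: 0.5 percentage points)

* the ZuQe standing at 1.0 h, as a percentage of the Zu charged
* part of the Zu charged that has reacted at 1.0 h

- percentages count the Zu that a species holds: one ZuZuQe counts as two
- in the second phase: Dz; everything else is in the first
- charges count per volume of the first phase; a concentration in a rate is the amount of a species over the volume of its own phase; every rate counts per litre of the first phase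
- the numbers in the tables scatter with a standard deviation of 0.5 percentage points
- steps under discussion: Qe <-> Dz; Zu + Qe <-> ZuQe; Qe + Jy -> QeJy; Zu + ZuQe -> ZuZuQe
- the earlier runs hold the two phases in the same ratio of volumes as the flask asked about

The rungs of this flask run as follows, fastest first. Qe comes over from Dz within the first readings, ZuQe going from 0.3% at 2.50 min to 4.3% at 6.00 min, a time shorter than τ, so afterwards Qe can be held steady and the approach treated as pseudo-first-order. Next comes τ itself, the rise of ZuQe. Last stands the passage of ZuQe into ZuZuQe, whose share these readings do not resolve, Zu and ZuQe together reading 101% at 30.0 min against a scatter of 0.5 points on each reading.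

My own reckoning takes the later slope times τ, carried to 30.0 min, as a gap of 7.4 points; the 1.32 lifetimes left before 1.0 h close 73.2% of it, so y comes to 22.8%, with cv above it by whatever ZuZuQe has taken. The forecast, saying "Fitting a relaxation with lag gives a plateau near 23% and a time constant near 20 min", gives y = 21.3% and cv = 22.3%, its y lying 1.5 points below this reckoning.

The flask gives y = 21.2% and cv = 22.8%.

    Qe ⇌ Dz, rate k1*([Qe] - [Dz]/K1) per volume of the first phase (partition coefficient = 2.90, kL = 0.290 min⁻¹)
    Zu + Qe ⇌ ZuQe (K = 0.860 L mol⁻¹, k = 0.0250 L mol⁻¹ min⁻¹)
    Qe + Jy → QeJy (k = 0.0240 L mol⁻¹ min⁻¹)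
    Zu + ZuQe → ZuZuQe (k = 0.00160 L mol⁻¹ min⁻¹)

The half-life of ZuQe by the turning of Zu + ZuQe into ZuZuQe alone, the other concentrations as charged, is 10 h, long against 1.0 h, and ZuZuQe stands at 1.64% then. The same flask read at 4.0 h has run 10.5 lifetimes, against 2.63 at 1.0 h; its ZuQe is still at 20.7%, while cv has reached 28.9% and ZuZuQe 8.21%.

(The numbers in the tables are simulated on assumed constants; scatter was added.)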